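Remark on the chemistry: the name is taken to mean exactly the structure of the SMILES string, 3,5,4'-trihydroxy-7-methoxy-8-prenylflavone. Flavone numbering is used for all intermediates (O1, C2, C3, C4, C4a, C5 to C8, C8a; ring A is the benzo ring, ring C the pyranone, ring B the aryl group on C2), and "prenyl" means 3-methylbut-2-en-1-yl.

## Analysis of the target

Isoanhydroicaritin (18) is a flavonol: a 4H-chromen-4-one (benzo ring A fused to pyranone ring C) with a 4-hydroxyphenyl group (ring B) on C2 and a hydroxyl on C3. Ring A is fully differentiated: a hydroxyl at C5 hydrogen-bonded to the C4 carbonyl, a hydrogen at C6, a methyl ether at C7 and a prenyl chain at C8, next to the ring oxygen O1. There is no stereocentre, and the side-chain alkene ends in two identical methyl groups, so no stereochemical relationship has to be set. The sensitive functions are the trisubstituted prenyl alkene, the electron-rich ring A with its open C6 position, and three hydroxyl groups of different acidity. The alkene is attacked by protic and Lewis acids (addition, or cyclisation onto a neighbouring phenolic oxygen to a chroman), by peracids and by hydrogenation. The difficulty is therefore regiochemistry and chemoselectivity: prenyl at C8 and not C6, the C7 oxygen methylated while the C5 and C4' oxygens end free, and C3 oxygenated without touching the alkene. The strategy rests on C4 being an aryl ketone carbon bonded to C4a, whose neighbour C8a carries O1. C4 can therefore enter as the formyl carbon of a salicylaldehyde, with the phenolic oxygen that becomes O1 holding a metal next to the formyl C–H bond. C3 and C2 then arrive together as the ylide carbon and the carbonyl carbon of an aroylmethyl sulfoxonium ylide.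

## Retrosynthetic reasoning

**18 to 17 (O–C bonds at C5 and C4').** The two free phenols are masked until the end, as a methyl ether at C5 and a benzyl ether at C4'. A free C4' phenol would be acylated when the ylide is made, and a free C5 hydroxyl would offer the catalyst a second phenoxide beside the formyl group. The C5 ether sits peri to the C4 carbonyl and can be cleaved through a six-membered boron chelate, whereas the C7 ether has no such neighbour. Benzyl is chosen at C4' because it can be ionised at low temperature in the presence of a cation trap; hydrogenolysis would not spare the prenyl alkene. The forward step must cleave both ethers in one Lewis acid treatment and leave the C7 methyl ether and the alkene alone.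

**17 to 14 (C3–O bond).** The C3 hydroxyl is removed next, leading to flavone 14. It cannot be carried through the ring closure, because C3 comes from the carbanionic carbon of a sulfoxonium ylide, which cannot bear an oxygen substituent. In 14, C3–H is the only hydrogen on ring C and lies beside the C4 carbonyl, so it can be lithiated (15), borylated (16) and oxidised. The forward sequence must oxidise a C–B bond without epoxidising the prenyl alkene.

**14 to 8 and 12 (C3–C4 and O1–C2; ring C).** This is the central disconnection. Cutting both bonds that join the three-atom C2–C3–C4 bridge to ring A and to itself gives salicylaldehyde 8, which holds C4 and O1, and ylide 12, which holds C3, C2 and ring B. It is made here because 8 has a single free phenolic oxygen, and that oxygen lies next to the prenyl group, so the fusion can only give the 8-prenyl flavone. The same oxygen is the handle that brings a metal to the formyl C–H bond. The forward reaction must insert the ylide carbon into that C–H bond to give diketone 13, and then close O1–C2 by dehydration, in one operation.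

**12 to 9 and 10 (acyl C–C bond).** The ylide is cut between its carbanionic carbon and the carbonyl. Both pieces are commercial: sulfoxonium salt 9 supplies methylide 11, and acid chloride 10 carries ring B with its benzyl ether already in place. The forward step is a C-acylation in which a second equivalent of 11 acts as base.

**8 to 6 (C4–C4a bond).** The formyl group is removed to give phenol 6. In 6 one ortho position of the hydroxyl is blocked by the prenyl group, so a phenoxide-directed formylation (through salicyl alcohol 7) can only enter at the remaining one, between the hydroxyl and a methoxy group.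

**6 to 5, then 2 and 3, then 1 (C8–CH2 bond).** The prenyl group is disconnected from the ring at the carbon flanked by two oxygens. Phenol 1 is protected as acetal ether 2, whose directing group steers lithiation to the carbon between it and a methoxy group (aryllithium 4). Alkylation with bromide 3 gives 5 and deprotection gives 6. The forward sequence must lithiate next to the acetal ether and not between the two methoxy groups, and must couple at the primary carbon of 3.

## Alternatives that were turned down

**Alternative 1:** Ring A is taken apart at C8–C8a and C4a–C5, so the arene is assembled from two acyclic pieces. The electron-rich diene A1 (a silyl ketene acetal that already carries the prenyl chain) would add to the bromoalkynyl ketone A2 in a Diels–Alder reaction. The adduct would aromatise by eliminating its methoxy group and, after desilylation, give phenol A3, with bromine on C8a and, on C4a, the ketone that carries the future C3 oxygen as a MOM ether.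
- For: the polarisation of both partners fixes every ring A substituent in one step, so prenyl can only arrive at C8. The C5 oxygen emerges free and the C7 oxygen methylated, so no selective demethylation is needed. C3 is oxygenated from the start. On these three points it is stronger than the chosen route.
- Against: A1 is substituted at its reacting terminus and is hydrolytically fragile, A2 is a reactive haloalkynyl ketone, and both need several steps of preparation. The effort goes into a benzene ring that can be bought.
- Against: A3 is still far from the target. C2 and ring B must be attached by acylation of the ketone, and O1–C8a must be closed by displacing a bromide flanked by the prenyl and acyl groups on an electron-rich ring, a demanding C–O arylation.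
- Comparison: the chosen strategy starts from a commercial phenol with O1 already on the ring, reaches its key step in four routine operations and forms ring C in one catalytic step. It pays for this with a late C3 hydroxylation and a final selective ether cleavage.

**Alternative 2:** Ring A is again built from small pieces, by cutting C8–C8a, C6–C7 and C4a–C8a. Heating cyclobutenone A4 with the prenyl-substituted methyl ynol ether A5 would set off a cascade: four-electron ring opening of A4, [2+2] addition to the alkyne, a second ring opening and a six-electron electrocyclisation, ending in phenol A6.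
- For: the cascade is regiospecific and needs no protecting group. It places the prenyl group between the hydroxyl and the methoxy group with no site-selectivity question; in this respect it is stronger than the directed lithiation of step 2.
- Against: A6 is only the counterpart of phenol 6 (ethyl instead of methyl on the future C5 oxygen), which the chosen route reaches in three standard steps from 1.
- Against: A5 is a volatile, sensitive ynol ether that has to be made, and the ketene intermediates are generated next to a pendant alkene with which they can add intramolecularly.
- Against: ring C, the C3 oxygen and the final dealkylation are still ahead, so a second strategy for the pyranone would be needed anyway.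
- Comparison: the chosen route spends its one unusual step on ring C, where the flavone skeleton is actually built, and accepts a directed metalation for the ring A pattern.

**Alternative 3:** Ring C is cut at C3–C4 and O1–C8a, which makes ring A the electrophile in both bond formations. The lithium enolate of the α-alkoxy ketone A7 would be C-acylated by the fluorobenzoyl chloride A8. Heating with K2CO3 would then make the enolate oxygen of the acylation product displace the ortho fluoride, closing the pyranone as flavone A9.
- For: it is convergent, needs no transition metal, and brings the C3 oxygen in with A7, so the lithiation, borylation and oxidation of step 7 disappear. On that point it is the stronger plan.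
- Against: A8 is not commercial. Its prenyl and carboxyl groups must both be placed next to fluorine on a fluoroarene by two directed metalations, which costs about as many steps as aldehyde 8 and raises the site-selectivity question twice.
- Against: the leaving fluoride is activated only by the acyl group, which is itself deactivated by methoxy donors ortho and para to the carbon that bears it. Substitution at a position flanked by the prenyl chain is therefore uncertain, and O-acylation of the enolate competes with C-acylation.
- Against: selective Lewis acid cleavage of the C5 methyl ether is still required at the end, so the prenyl alkene is not spared that treatment.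
- Comparison: the chosen strategy keeps O1 on ring A from the commercial phenol, avoids any C–O arylation, and lets chelation enforce the one chemoselective event of ring closure. The step counts of the two plans are expected to be similar.

Key step: step 6

## Route

Step 1
Reactants: 1 3,5-dimethoxyphenol
Product: 2 1,3-dimethoxy-5-(methoxymethoxy)benzene
Conditions: NaH, MOMCl, DMF, 0 °C to rt
Reagents that add atoms: chloromethyl methyl ether (MOMCl), COCCl
Why: Williamson-type O-alkylation of the sodium phenoxide by the α-chloro ether. The MOM acetal is chosen because it is a stronger ortho-directing group than methoxy for step 2 and can later be removed without touching the methyl ethers.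

Step 2
Reactants: 2 1,3-dimethoxy-5-(methoxymethoxy)benzene; 3 prenyl bromide (1-bromo-3-methylbut-2-ene)
Product: 5 1,5-dimethoxy-3-(methoxymethoxy)-2-(3-methylbut-2-en-1-yl)benzene, via aryllithium 4 (not isolated)
Conditions: n-BuLi, THF, 0 °C; then CuBr·SMe2 (10 mol%), 3, −78 °C to rt
Reagents that add atoms: n-butyllithium, [Li]CCCC (lithium of intermediate 4 only)
Why: Directed ortho-metalation: the acetal oxygens of the MOM group and the neighbouring methoxy group together should place lithium on the carbon between them (two equivalent sites) in preference to the carbon between the two methoxy groups. Copper-catalysed allylic substitution of the aryl nucleophile at the primary carbon of 3 then gives the linear prenyl arene.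

Step 3
Reactants: 5 1,5-dimethoxy-3-(methoxymethoxy)-2-(3-methylbut-2-en-1-yl)benzene
Product: 6 3,5-dimethoxy-2-(3-methylbut-2-en-1-yl)phenol
Conditions: HCl (cat., conc. aq.), MeOH, rt to 40 °C
Reagents that add atoms: none
Why: Acid-catalysed methanolysis (acetal exchange) of the aryl MOM ether. Dilute acid near room temperature should leave the methyl ethers intact and be too weak to add the freed phenol across the prenyl alkene.

Step 4
Reactants: 6 3,5-dimethoxy-2-(3-methylbut-2-en-1-yl)phenol
Product: 8 2-hydroxy-4,6-dimethoxy-3-(3-methylbut-2-en-1-yl)benzaldehyde, via salicyl alcohol 7 (not isolated)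
Conditions: MgCl2, Et3N, (CH2O)n, MeCN, reflux; aq. HCl work-up
Reagents that add atoms: paraformaldehyde (reacts as formaldehyde), C=O
Why: Magnesium-mediated ortho-formylation (Casnati–Skattebøl reaction): the magnesium phenoxide delivers formaldehyde to the ortho carbon, and salicyl alcohol 7 is oxidised by a second formaldehyde through an Oppenauer-type hydride transfer. Only one ortho position of 6 is free, so the formyl group can only enter between the hydroxyl and a methoxy group.

Step 5
Reactants: 9 trimethylsulfoxonium iodide; 10 4-(benzyloxy)benzoyl chloride
Product: 12 1-[4-(benzyloxy)phenyl]-2-[dimethyl(oxo)-λ6-sulfanylidene]ethan-1-one, via dimethylsulfoxonium methylide 11 (not isolated)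
Conditions: 9 (3 equiv), KOtBu (3 equiv), THF, reflux; then 10 (1 equiv), 0 °C to rt
Reagents that add atoms: none
Why: C-acylation of the Corey–Chaykovsky methylide 11 by the aroyl chloride; a second equivalent of 11 removes the acidic proton of the acylated sulfoxonium salt to give the stabilised β-keto sulfoxonium ylide. The benzyl ether is inert to these conditions.

Step 6
Reactants: 8 2-hydroxy-4,6-dimethoxy-3-(3-methylbut-2-en-1-yl)benzaldehyde; 12 1-[4-(benzyloxy)phenyl]-2-[dimethyl(oxo)-λ6-sulfanylidene]ethan-1-one
Product: 14 2-[4-(benzyloxy)phenyl]-5,7-dimethoxy-8-(3-methylbut-2-en-1-yl)-4H-chromen-4-one, via ortho-hydroxyaryl diketone 13 (not isolated)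
Conditions: [Cp*RhCl2]2 (4 mol%), AgSbF6 (16 mol%), NaOAc (1 equiv), ClCH2CH2Cl, 80 °C
Reagents that add atoms: none
Why: Chloride abstraction by AgSbF6 gives a cationic Cp*Rh species of trivalent rhodium that binds the phenoxide of 8; acetate-assisted concerted metalation–deprotonation of the adjacent formyl C–H bond then gives a five-membered acyl rhodacycle. The nucleophilic carbon of ylide 12 adds to rhodium and dimethyl sulfoxide leaves to give a rhodium carbene; 1,1-migratory insertion of the acyl group into the carbene forms C3–C4, and protonation of the rhodium–carbon and rhodium–oxygen bonds releases diketone 13 and returns the catalyst. Ring C closes from 13 without a separate operation: the phenolic oxygen adds to the aroyl carbonyl carbon C2 in a 6-exo-trig sense to a six-membered hemiketal, and loss of water gives the conjugated pyranone, which forms O1–C2. The closest known reaction type is the rhodium-catalysed formyl C–H annulation of salicylaldehydes with aroyl sulfoxonium ylides to chromones, applied here to a more substituted aldehyde. No stereocentre is formed. The step needs chemoselectivity for the formyl C–H bond over the aryl C–H bonds of 8 and 12 and over the prenyl alkene; this is secured by the ortho phenoxide, which places rhodium within reach of the formyl hydrogen only, and by the trisubstituted alkene being a poor ligand and a poor insertion partner. Regiochemistry is fixed by the substrate, since the only free ring A oxygen of 8 is the one next to the prenyl group, so the chain can only end up at C8; NaOAc keeps the medium buffered so that the free ortho-prenylphenol is not cyclised by adventitious acid before it is consumed.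

Step 7
Reactants: 14 2-[4-(benzyloxy)phenyl]-5,7-dimethoxy-8-(3-methylbut-2-en-1-yl)-4H-chromen-4-one
Product: 17 2-[4-(benzyloxy)phenyl]-3-hydroxy-5,7-dimethoxy-8-(3-methylbut-2-en-1-yl)-4H-chromen-4-one, via C3-lithiated flavone 15 (not isolated), via dimethyl flavon-3-ylboronate 16 (not isolated)
Conditions: LiN(iPr)2, THF, −78 °C; B(OMe)3, −78 °C to rt; AcOH, 30% aq. H2O2, 0 °C
Reagents that add atoms: lithium diisopropylamide, [Li]N(C(C)C)C(C)C (lithium of 15 only); trimethyl borate, COB(OC)OC (boron and methoxy groups of 16 only); hydrogen peroxide, OO (oxygen at C3 of 17)
Why: Lithiation–borylation–oxidation: C3–H is the only ring C hydrogen and the C4 carbonyl oxygen guides the lithium amide to it, so deprotonation at −78 °C should give 15, which is trapped as boronate 16. Oxidation proceeds by 1,2-migration of C3 from boron to oxygen in the hydroperoxide adduct; cold, acetic acid-buffered peroxide is not expected to epoxidise the prenyl alkene.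

Step 8
Reactants: 17 2-[4-(benzyloxy)phenyl]-3-hydroxy-5,7-dimethoxy-8-(3-methylbut-2-en-1-yl)-4H-chromen-4-one
Product: 18 isoanhydroicaritin, 3,5-dihydroxy-2-(4-hydroxyphenyl)-7-methoxy-8-(3-methylbut-2-en-1-yl)-4H-chromen-4-one
Conditions: BCl3 (1 M in CH2Cl2), C6HMe5, CH2Cl2, −78 °C to 0 °C; MeOH, then aq. NaHCO3
Reagents that add atoms: none
Why: Lewis acid ether cleavage: BCl3 bridges the C4 carbonyl and the peri C5 methoxy group and cleaves that methyl ether through a six-membered chelate, while the unchelated C7 ether stays. The benzyl ether ionises at low temperature, and pentamethylbenzene captures the benzyl cation by Friedel–Crafts alkylation before it can attack ring A or the alkene; the prenyl group has no free ortho oxygen onto which it could cyclise.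

## Compound list

1 | 3,5-dimethoxyphenol | COc1cc(O)cc(OC)c1 | starting material
2 | 1,3-dimethoxy-5-(methoxymethoxy)benzene | COCOc1cc(OC)cc(OC)c1 | intermediate
3 | prenyl bromide (1-bromo-3-methylbut-2-ene) | CC(C)=CCBr | starting material
4 | [2,4-dimethoxy-6-(methoxymethoxy)phenyl]lithium | [Li]c1c(OC)cc(OC)cc1OCOC | intermediate (not isolated)
5 | 1,5-dimethoxy-3-(methoxymethoxy)-2-(3-methylbut-2-en-1-yl)benzene | COCOc1cc(OC)cc(OC)c1CC=C(C)C | intermediate
6 | 3,5-dimethoxy-2-(3-methylbut-2-en-1-yl)phenol | COc1cc(O)c(CC=C(C)C)c(OC)c1 | intermediate
7 | 2-(hydroxymethyl)-3,5-dimethoxy-6-(3-methylbut-2-en-1-yl)phenol (as its magnesium phenoxide) | COc1cc(OC)c(CO)c(O)c1CC=C(C)C | intermediate (not isolated)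
8 | 2-hydroxy-4,6-dimethoxy-3-(3-methylbut-2-en-1-yl)benzaldehyde | COc1cc(OC)c(C=O)c(O)c1CC=C(C)C | intermediate
9 | trimethylsulfoxonium iodide | C[S+](C)(C)=O.[I-] | starting material
10 | 4-(benzyloxy)benzoyl chloride | O=C(Cl)c1ccc(OCc2ccccc2)cc1 | starting material
11 | dimethylsulfoxonium methylide | C=S(C)(C)=O | intermediate (not isolated)
12 | 1-[4-(benzyloxy)phenyl]-2-[dimethyl(oxo)-λ6-sulfanylidene]ethan-1-one | O=C(C=S(C)(C)=O)c1ccc(OCc2ccccc2)cc1 | intermediate
13 | 1-[4-(benzyloxy)phenyl]-3-[2-hydroxy-4,6-dimethoxy-3-(3-methylbut-2-en-1-yl)phenyl]propane-1,3-dione | COc1cc(OC)c(C(=O)CC(=O)c2ccc(OCc3ccccc3)cc2)c(O)c1CC=C(C)C | intermediate (not isolated)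
14 | 2-[4-(benzyloxy)phenyl]-5,7-dimethoxy-8-(3-methylbut-2-en-1-yl)-4H-chromen-4-one | COc1cc(OC)c2c(=O)cc(-c3ccc(OCc4ccccc4)cc3)oc2c1CC=C(C)C | intermediate
15 | {2-[4-(benzyloxy)phenyl]-5,7-dimethoxy-8-(3-methylbut-2-en-1-yl)-4-oxo-4H-chromen-3-yl}lithium | [Li]c1c(-c2ccc(OCc3ccccc3)cc2)oc2c(CC=C(C)C)c(OC)cc(OC)c2c1=O | intermediate (not isolated)
16 | dimethyl {2-[4-(benzyloxy)phenyl]-5,7-dimethoxy-8-(3-methylbut-2-en-1-yl)-4-oxo-4H-chromen-3-yl}boronate | COB(OC)c1c(-c2ccc(OCc3ccccc3)cc2)oc2c(CC=C(C)C)c(OC)cc(OC)c2c1=O | intermediate (not isolated)
17 | 2-[4-(benzyloxy)phenyl]-3-hydroxy-5,7-dimethoxy-8-(3-methylbut-2-en-1-yl)-4H-chromen-4-one | COc1cc(OC)c2c(=O)c(O)c(-c3ccc(OCc4ccccc4)cc3)oc2c1CC=C(C)C | intermediate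
18 | isoanhydroicaritin, 3,5-dihydroxy-2-(4-hydroxyphenyl)-7-methoxy-8-(3-methylbut-2-en-1-yl)-4H-chromen-4-one | COc1cc(O)c2c(=O)c(O)c(-c3ccc(O)cc3)oc2c1CC=C(C)C | target

## Step count and least certain steps

Total step count: 8 (steps 1 to 8). Longest linear sequence: 7 steps (1 → 2 → 5 → 6 → 8 → 14 → 17 → 18, that is steps 1, 2, 3, 4, 6, 7 and 8); step 5 is a one-step side branch.

**Step 6 (key step).** The most likely failure is loss of the directing group before C–H activation: the cationic silver and rhodium species, or acid formed from them, can add the free phenol across the neighbouring prenyl alkene to give a chroman. In addition the formyl group is flanked on both sides (hydroxyl and methoxy), so metalation and carbene insertion may be slow enough for the ylide to decompose or to undergo its own ketone-directed aryl C–H activation. The fallback replaces C–H activation by acetylide chemistry; it sets out from aldehyde 8 and comes back at flavone 14. 1-(Benzyloxy)-4-ethynylbenzene F1 is deprotonated with n-BuLi in THF to {[4-(benzyloxy)phenyl]ethynyl}lithium F2. An excess of F2 adds to the phenoxide of 8 and should give the racemic propargylic alcohol 2-{3-[4-(benzyloxy)phenyl]-1-hydroxyprop-2-yn-1-yl}-3,5-dimethoxy-6-(3-methylbut-2-en-1-yl)phenol F3. Oxidation with MnO2 in CH2Cl2 gives the ynone 3-[4-(benzyloxy)phenyl]-1-[2-hydroxy-4,6-dimethoxy-3-(3-methylbut-2-en-1-yl)phenyl]prop-2-yn-1-one F4. Amine-mediated (Et2NH, EtOH) 6-endo-dig addition of the phenolic oxygen to the ynone then closes ring C to 14.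

**Step 2.** The risk is misdirected lithiation, at the carbon between the two methoxy groups instead of the carbon next to the MOM ether, which would lead to the 6-prenyl series. A second risk is attack of the aryl nucleophile at the tertiary end of the allyl system, giving a 1,1-dimethylallyl arene. The fallback uses a sigmatropic shift in place of metalation; it sets out from phenol 1 and comes back at phenol 6, bypassing steps 1 to 3. O-Alkylation of 1 with 3-chloro-3-methylbut-1-yne F5 (K2CO3, KI, CuI cat., acetone, reflux) gives 1,3-dimethoxy-5-[(2-methylbut-3-yn-2-yl)oxy]benzene F6. Semihydrogenation (H2, Pd/CaCO3 poisoned with Pb(OAc)2, quinoline, EtOAc) gives 1,3-dimethoxy-5-[(2-methylbut-3-en-2-yl)oxy]benzene F7. Heating F7 in N,N-diethylaniline brings about the aromatic Claisen rearrangement, whose [3,3] shift delivers the linear prenyl group to an ortho carbon. The two ortho positions are equivalent, so 6 should result without a site-selectivity question and without exposure of the ortho-prenylphenol to acid.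

**Step 7.** The risk lies mainly in the oxidative work-up: peracetic acid formed from H2O2 and AcOH can epoxidise the electron-rich prenyl alkene, and the flavonol product is itself sensitive to excess peroxide. Incomplete borylation, which returns 14 on protonation, is the second possibility. The fallback oxygenates the carbanion directly and involves no boron; it sets out from flavone 14 and comes back at 17. Lithio species 15 is generated as before and quenched at −78 °C with bis(trimethylsilyl) peroxide (Me3SiOOSiMe3), an electrophilic oxygen source for aryl- and vinyllithiums. This should give 2-[4-(benzyloxy)phenyl]-5,7-dimethoxy-8-(3-methylbut-2-en-1-yl)-3-[(trimethylsilyl)oxy]-4H-chromen-4-one F8. The silyl ether is cleaved on work-up with K2CO3 in MeOH to give 17, and the alkene never meets a peracid.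

**Step 8.** The C5 demethylation needs warming towards 0 °C, and at that temperature BCl3 and the HCl formed from it may add to or cyclise the prenyl alkene, for example onto the C7 methoxy oxygen with loss of its methyl group, or may begin to cleave the C7 ether. The fallback separates the two cleavages so that the alkene meets BCl3 only at −78 °C; it sets out from 17 and comes back at 18. Chelation-controlled demethylation with MgI2 etherate (THF/toluene, 60 °C), in which iodide removes the methyl group of the magnesium-bound peri ether, should give 2-[4-(benzyloxy)phenyl]-3,5-dihydroxy-7-methoxy-8-(3-methylbut-2-en-1-yl)-4H-chromen-4-one F9. The benzyl ether of F9 is then cleaved with BCl3 and pentamethylbenzene in CH2Cl2 held at −78 °C, which gives 18.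

## Further compounds

F1 | step 6 | 1-(benzyloxy)-4-ethynylbenzene | C#Cc1ccc(OCc2ccccc2)cc1
F2 | step 6 | {[4-(benzyloxy)phenyl]ethynyl}lithium | [Li]C#Cc1ccc(OCc2ccccc2)cc1
F3 | step 6 | 2-{3-[4-(benzyloxy)phenyl]-1-hydroxyprop-2-yn-1-yl}-3,5-dimethoxy-6-(3-methylbut-2-en-1-yl)phenol (racemic) | COc1cc(OC)c(C(O)C#Cc2ccc(OCc3ccccc3)cc2)c(O)c1CC=C(C)C
F4 | step 6 | 3-[4-(benzyloxy)phenyl]-1-[2-hydroxy-4,6-dimethoxy-3-(3-methylbut-2-en-1-yl)phenyl]prop-2-yn-1-one | COc1cc(OC)c(C(=O)C#Cc2ccc(OCc3ccccc3)cc2)c(O)c1CC=C(C)C
F5 | step 2 | 3-chloro-3-methylbut-1-yne | C#CC(C)(C)Cl
F6 | step 2 | 1,3-dimethoxy-5-[(2-methylbut-3-yn-2-yl)oxy]benzene | COc1cc(OC)cc(OC(C)(C)C#C)c1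
F7 | step 2 | 1,3-dimethoxy-5-[(2-methylbut-3-en-2-yl)oxy]benzene | COc1cc(OC)cc(OC(C)(C)C=C)c1
F8 | step 7 | 2-[4-(benzyloxy)phenyl]-5,7-dimethoxy-8-(3-methylbut-2-en-1-yl)-3-[(trimethylsilyl)oxy]-4H-chromen-4-one | COc1cc(OC)c2c(=O)c(O[Si](C)(C)C)c(-c3ccc(OCc4ccccc4)cc3)oc2c1CC=C(C)C
F9 | step 8 | 2-[4-(benzyloxy)phenyl]-3,5-dihydroxy-7-methoxy-8-(3-methylbut-2-en-1-yl)-4H-chromen-4-one | COc1cc(O)c2c(=O)c(O)c(-c3ccc(OCc4ccccc4)cc3)oc2c1CC=C(C)C
A1 | alternative 1 | [(1,3-dimethoxy-7-methylocta-1,3,6-trien-1-yl)oxy]trimethylsilane (alkene geometry not specified) | COC(O[Si](C)(C)C)=CC(OC)=CCC=C(C)C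
A2 | alternative 1 | 4-bromo-1-(methoxymethoxy)but-3-yn-2-one | COCOCC(=O)C#CBr
A3 | alternative 1 | 1-[2-bromo-6-hydroxy-4-methoxy-3-(3-methylbut-2-en-1-yl)phenyl]-2-(methoxymethoxy)ethan-1-one | COCOCC(=O)c1c(O)cc(OC)c(CC=C(C)C)c1Br
A4 | alternative 2 | 3-ethoxycyclobut-2-en-1-one | CCOC1=CC(=O)C1
A5 | alternative 2 | 1-methoxy-5-methylhex-4-en-1-yne | COC#CCC=C(C)C
A6 | alternative 2 | 5-ethoxy-3-methoxy-2-(3-methylbut-2-en-1-yl)phenol | COc1cc(OCC)cc(O)c1CC=C(C)C
A7 | alternative 3 | 2-(methoxymethoxy)-1-[4-(methoxymethoxy)phenyl]ethan-1-one | COCOCC(=O)c1ccc(OCOC)cc1
A8 | alternative 3 | 2-fluoro-4,6-dimethoxy-3-(3-methylbut-2-en-1-yl)benzoyl chloride | COc1cc(OC)c(C(=O)Cl)c(F)c1CC=C(C)C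
A9 | alternative 3 | 5,7-dimethoxy-3-(methoxymethoxy)-2-[4-(methoxymethoxy)phenyl]-8-(3-methylbut-2-en-1-yl)-4H-chromen-4-one | COCOc1c(-c2ccc(OCOC)cc2)oc2c(CC=C(C)C)c(OC)cc(OC)c2c1=O
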